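If each initiator begins one chain, each protic impurity costs one free monomer, and a flask uses up both, its average chain cannot pass the ceiling length, the free monomer charge less the protic impurity charge, over the initiator charge: 103 for red and 328 for grey.

| flask | free monomer | protic impurity | initiator | remark | time |
|---|---|---|---|---|---|
| south-east | 0.14 M | 6.5 mM | 1.2 mM | run made earlier |  |
| west | 0.21 M | 6.5 mM | 1.2 mM | run made earlier |  |
| north-west | 0.29 M | 6.5 mM | 1.2 mM | run made earlier |  |
| red | 0.13 M | 6.50 mM | 1.2 mM |  | 30 h |
| grey | 0.40 M | 6.50 mM | 1.2 mM |  | 30 h |

| run | time / h | monomer in chains / % |
|---|---|---|
| south-east | 2.00 | 11 |
| south-east | 5.00 | 40 |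
| south-east | 10.0 | 68 |
| south-east | 15.0 | 79 |
| south-east | 20.0 | 89 |
| west | 4.00 | 35 |
| west | 8.00 | 60 |
| west | 12.0 | 73 |
| west | 15.0 | 82 |
| west | 20.0 | 89 |
| north-west | 2.00 | 20 |
| north-west | 5.00 | 45 |
| north-west | 10.0 | 72 |
| north-west | 15.0 | 85 |
| north-west | 20.0 | 88 |

(scatter of a reading: 2 percentage points)

- which of the two ends with the longer chains by the average number of monomer units in a chain (chains begun, living or dead) ("neither" if they lie within 10 %) (red / grey / neither)
- average number of monomer units in a chain (chains begun, living or dead) at the end, red
- average number of monomer units in a chain (chains begun, living or dead) at the end, grey

- the average divides the monomer in chains by the number of chains begun, living and dead together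
- the numbers in the tables scatter by 2 percentage points (one standard deviation)
- the earlier runs do not show the number of chains; that part of a forecast is a guess

Two runs give the pace separately. The south-east run, from 5.00 h to 20.0 h, reads a first-order constant of 0.113 /h. The north-west run, with twice the free monomer, reads 0.101 /h. These readings agree within their scatter, so the uptake of free monomer looks pseudo-first-order, and by the south-east constant 96.6 % of the charge should stand in chains at 30 h in red and in grey.

Two counts of chains then part for red. Counting initiator plus protic impurity as chains begun gives an average of 16.3, and counting initiator alone gives 105. The earlier runs do not show the number of chains, so this reckoning takes the initiator count, as a guess. Red's 105 then stands above its ceiling, so the estimate for red is the ceiling, 103. Grey's 322 stands below its ceiling, so the estimate for grey is 322.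

The forecast differs from this reckoning. It guessed about 4 mM of chains and gave 31 for red and 96 for grey, with grey longer, holding that the impurity “most likely acts by transfer, ending a chain and starting a new one”.

    free monomer + living end → monomer in chains + living end, rate k1*[living end]*[free monomer] (k = 110 /M/h)
    free monomer + initiator → living end + monomer in chains (k = 8.10 /M/h)
    protic impurity + free monomer → quenched substrate (k = 37.0 /M/h)

Grey ends longer, with 321 against 101 in red. Red holds 5.00 % of its free monomer charge as quenched substrate at 30.0 h, and its living end stands at 0.00120 M, the initiator charge. Red has reached 98.1 % of its ceiling of 103. The same grey flask read at 8.0 h is the further case: its ceiling of 328 times the first-order fraction from the south-east constant gives 195, and the flask stands at 209.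

(Readings and results are calculated with constants of no real substance; noise was put on by code.)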